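Locants follow the target throughout: C1 is the quaternary carbinol, C2 and C3 the free carbinols, C4 the ring benzoate carbon, C5=C6 the alkene (C6 on C1), C7 the exocyclic CH2; O-n is the oxygen on Cn.

## Structural features

The target is a single cyclohexene ring carrying one exocyclic carbon, C7H2OBz on C1, and C1–C4 are four contiguous stereocentres that run from one end of the C5=C6 alkene to the other. C1 is a quaternary, tertiary allylic carbinol, C2 and C3 are free secondary carbinols, and C4 is a secondary allylic benzoate. The ring oxygens O-1 to O-4 alternate faces (all-trans), so C7 is cis to O-2 and O-4, and the configuration is 1R,2S,3S,4S. Three things are fragile: two benzoates sit beside three free hydroxyls (acyl migration under base), both C1–O and C4–O are allylic (ionisation by strong acid or by zerovalent palladium), and any C1 ketone on the way has an acidic C2–H with an oxygen on C3 (β-elimination, then aromatisation). The real difficulty is twofold: telling four ring oxygens apart while fixing the absolute configuration, and building the quaternary C1 with C7 on the face cis to O-2. The key step exploits the fact that O-1 and O-4 are both allylic to C5=C6 and that the O-1 to O-4 pattern is that of conduritol B. With four identical carbonates, ionisation at C4 (or C1) gives an η3-allyl over C4–C5–C6 whose three remaining carbonate-bearing carbons make it meso, so a racemate converges and Pd2(dba)3 with a chiral bisphosphine can put benzoates on O-1 and O-4 only, one of them being the C4 benzoate of the target and the other marking C1.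

## Logic of the disconnections

19 from 18: the two acetal C–O bonds on O-2 and O-3 are cut last. A free trans-diol beside benzoates invites acyl migration, so it is unveiled only at the end. The forward step must use acid mild enough to leave the esters and the allylic C–O bonds alone.

18 from 17 and 9: the O-7–acyl bond is cut. This removes one ester and leaves a diol whose two hydroxyls differ strongly (primary against hindered tertiary). The forward acylation must touch only the primary one.

17 from 16: the C1–O and C7–O bonds are cut together (syn-dihydroxylation retron). This removes the quaternary stereocentre and leaves a planar exocyclic alkene. The forward step must choose the exocyclic alkene over the ring alkene and the face anti to O-2.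

16 from 15: the C1=C7 bond is cut, removing the only carbon not present in the six-membered ring. The forward methylenation must be non-basic, because the ketone is enolisable and flanked by oxygen, and must spare the benzoate and the acetal.

15 from 14: the C1 carbonyl is taken back to the carbinol, so that C1 is again a normal stereocentre of the all-trans series. The forward oxidation must be neutral and selective for the allylic alcohol.

14 from 13: the O-1–benzoyl bond is re-formed. 13 is C2-symmetric, so its two benzoates are homotopic and loss of either gives 14. The forward step only has to stop after one cleavage.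

13 from 12: the acetal C–O bonds on O-2 and O-3 are cut. The acetal is chosen because it is base-stable, locks O-2 and O-3 equatorial (which later steers the osmylation and disfavours β-elimination from 15), and leaves under mild acid. The forward step must close a trans-fused dioxolane without moving the benzoates.

12 from 11: the O-2 and O-3 carbonate bonds are cut. The carbonates are needed as leaving groups in the key step, but they are more base-labile than the benzoates and would survive neither the basic benzoate cleavage nor the reducing Zn/CH2Br2/TiCl4 methylenation, so they are exchanged here. The forward removal must be reductive and leave the benzoates.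

11 from 8 and 9: the C1–O and C4–O benzoate bonds are cut. This is the strategic cut: it removes the difference between the allylic and non-allylic oxygens and all absolute stereochemistry, giving a racemic, fully symmetric tetra-ester. The forward step must convert both enantiomers of 8, substitute only at the allylic termini with retention, choose one enantiomeric series, and consume two equivalents of 9.

8 from 6 and 7: four O–acyl bonds are cut, so the forward step consumes four equivalents of 7. The four groups must be identical, since only then is the allyl intermediate of the key step meso.

6 from 5: four acetate O–acyl bonds are cut; the forward step is a plain ester exchange.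

5 from 3 (through 4): the C2–O and C3–O bonds are cut back to C–Br bonds. The forward substitution must proceed with retention at both carbons, which neighbouring acetates secure.

3 from 2: the C1–H and C4–H bonds are cut (carbinols back to ketones). The forward reduction must place each hydroxyl trans to the adjacent bromine.

2 from 1: the two C–Br bonds are cut, leaving a flat, achiral quinone. The forward addition must stop at one alkene and be anti.

## Other disconnections considered

Alternative 1: All ring oxygens except O-3 and O-4 are removed and the ring is traced to cyclohexa-1,3-diene A1. Forward, chiral N,N'-bis(3,5-di-tert-butylsalicylidene)-1,2-cyclohexanediaminomanganese chloride with NaOCl would epoxidise one alkene to the vinyl oxirane A2 (1R,6S), whose oxygen becomes O-3. Benzoate opening at the allylic carbon with inversion would then give the trans O-3/O-4 pair with the C4 benzoate in place.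
- In its favour: the absolute configuration is set catalytically in the first step from a very cheap diene, and the C4 benzoate arrives by a clean SN2 opening. On early step economy this is better than the chosen plan, which spends five steps before its asymmetric step.
- Against it here: A2 leaves C1 and C2 as bare methylene groups, so O-2, O-1 and C7 each need their own allylic oxidation or transposition with separate regio- and stereochemical questions. The enantioselectivity of this type of epoxidation on a cyclic cis-diene is not expected to be complete, nothing later corrects it, and A2 is volatile and acid-sensitive.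
- Comparison: on structure the chosen plan starts with all four ring oxygens in the right relative configuration and Alternative 1 with two. On mechanism both rely on catalyst control, but the allylic substitution has a second, self-correcting substitution. On overall step economy the oxidation relay is likely to cancel the early gain. Both plans build the quaternary C1 late, so on that point they are equal.

Alternative 2: The C1–C2 and C3–C4 bonds are cut (Diels–Alder retron), giving 3-hydroxy-2-pyrone A3 and (E)-hex-3-ene-2,5-dione A4. Forward, a chiral bifunctional amine base would deprotonate the 3-hydroxyl of A3, hold A4 by hydrogen bonding, and deliver the bridged lactone A5.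
- In its favour: one step would build the ring, the quaternary carbinol C1 with C7 already attached as the lactone carbonyl, and all four stereocentres. The trans dienophile guarantees the C2/C3 trans relationship and the lactone bridge marks C4 and C7. On skeleton construction and on the hardest centre this is better than the chosen plan, which needs four steps after its key step to make C1.
- Against it here: the acetyl groups on C2 and C3 are only placeholders for oxygen, so both need a retentive Baeyer–Villiger oxidation beside an alkene and a strained α-hydroxy lactone. The bridged lactone can lose CO2 on warming. A doubly activated dienophile invites an uncatalysed background reaction that would erode enantio- and endo/exo control (the acetyl next to the carbinol bridgehead must end syn to the lactone bridge). The acetates on O-2/O-3 must later be removed beside the benzoates on O-4/O-7.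
- Comparison: on structure Alternative 2 is the more convergent. On mechanism its stereocontrol rests on a single event with no correction, against a meso intermediate and a proof-reading second substitution in the chosen plan. On step economy it could be shorter if the two oxidations and the ester differentiation went cleanly, which is the open question. Both plans end with the same problem of keeping benzoates in place beside free hydroxyls, so there they are equal.

Alternative 3: The C1–O and C2–O bonds are cut back to the arene, benzoic acid A6 (identical with 9). Forward, whole cells expressing benzoate 1,2-dioxygenase (a blocked mutant of Ralstonia eutropha) would add O2 across the ipso and ortho carbons to give the (1S,2R)-cis-diol acid A7.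
- In its favour: quaternary C1, with C7 attached and with the correct absolute configuration, comes in one enzymatic step from a commodity chemical. On the hardest centre and on enantiopurity this is the equal or the better of the chosen plan.
- Against it here: O-2 arrives cis to O-1, so C2 must be inverted at a hindered allylic carbinol next to a quaternary centre (risk of SN2' or elimination). The C3=C4 alkene of the diene must then be oxidised regioselectively and trans, with benzoate ending on C4. The acid must be reduced to CH2OH on a diene that aromatises easily by dehydration. The fermentation needs an organism and equipment that are not shelf items.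
- Comparison: on structure the two plans are complementary, since the enzyme gives C1/C7 first and must add O-3/O-4 and correct O-2, while the chosen route gives O-1 to O-4 first and must add C7. On mechanism enzyme control is absolute, but the later substrate-controlled steps on a reactive diene carry more selectivity questions than the osmylation of the chosen plan. On step economy Alternative 3 could be comparable or somewhat shorter, at the cost of the inversion and of practicality.

Key step: step 6

Assumption: the sense of induction is taken from the way this ligand class treats simple meso cycloalkenyl allylpalladium cations, which points to the ligand from (1S,2S)-diaminocyclohexane for the (1S,2R,3R,4S) series; if the substituted allyl responds in the opposite sense, the (1R,2R) ligand is used and nothing else changes.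

## Route

Step 1
Reactants: 1 1,4-benzoquinone
Product: 2 racemic trans-5,6-dibromocyclohex-2-ene-1,4-dione
Conditions: Br2 (1.0 equiv), CH2Cl2, 0 °C, dark
Reagents that add atoms: bromine, BrBr
Why: Electrophilic anti addition of bromine across one C=C (bromonium opening) gives the trans dibromide; the remaining alkene is flanked by two carbonyls and too electron-poor to add a second equivalent.

Step 2
Reactants: 2 racemic trans-5,6-dibromocyclohex-2-ene-1,4-dione
Product: 3 racemic all-trans 5,6-dibromocyclohex-2-ene-1,4-diol (each OH trans to the neighbouring Br, the two Br trans)
Conditions: NaBH4, MTBE/H2O, 0 °C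
Reagents that add atoms: none
Why: Borohydride 1,2-reduction of both carbonyls; axial hydride delivery to the half-chair with pseudo-equatorial bromines should leave each new hydroxyl trans to its neighbouring bromine, and any minor epimer is removed by crystallisation.

Step 3
Reactants: 3 racemic all-trans 5,6-dibromocyclohex-2-ene-1,4-diol
Product: 5 racemic conduritol B tetraacetate (all-trans cyclohex-5-ene-1,2,3,4-tetrayl tetraacetate), via dibromo diacetate 4 (not isolated)
Conditions: Ac2O (excess), AcOH, 100 °C; then KOAc (4 equiv), reflux
Reagents that add atoms: acetic anhydride (two equivalents), CC(=O)OC(C)=O.CC(=O)OC(C)=O; potassium acetate (two equivalents), [K+].CC(=O)[O-].[K+].CC(=O)[O-]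
Why: Thermal O-acetylation of both hydroxyls gives 4; each trans acetate then displaces its neighbouring bromide (anchimeric assistance, cis-fused acetoxonium ion) and acetate reopens the ion with inversion, so oxygen replaces bromine with net retention and the all-trans tetraacetate results. Opening both ions at the same kind of ring carbon gives the same racemate either way, and the meso isomer from mixed opening is removed by crystallisation.

Step 4
Reactants: 5 racemic conduritol B tetraacetate
Product: 6 racemic conduritol B (all-trans cyclohex-5-ene-1,2,3,4-tetrol)
Conditions: NaOMe (cat.), MeOH, rt; sulfonic acid resin (H+ form)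
Reagents that add atoms: none
Why: Zemplén transesterification; methoxide is regenerated, methyl acetate is the only by-product and no C–O bond at a stereocentre is broken.

Step 5
Reactants: 6 racemic conduritol B; 7 2,2,2-trichloroethyl chloroformate
Product: 8 racemic conduritol B tetrakis(2,2,2-trichloroethyl carbonate)
Conditions: 7 (5 equiv charged, 4 equiv consumed), pyridine, DMAP (cat.), CH2Cl2, 0 °C to rt
Reagents that add atoms: 2,2,2-trichloroethyl chloroformate (the three further equivalents of 7), ClC(=O)OCC(Cl)(Cl)Cl.ClC(=O)OCC(Cl)(Cl)Cl.ClC(=O)OCC(Cl)(Cl)Cl
Why: Exhaustive O-acylation (carbonate formation): each of the four secondary hydroxyls takes one molecule of 7 by addition–elimination at the acyl carbon, with DMAP as acyl-transfer catalyst and pyridine binding the HCl, so four equivalents of 7 are consumed. The result is four identical, strongly activated leaving groups, which is what the key step needs, and no stereocentre is touched.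

Step 6
Reactants: 8 racemic conduritol B tetrakis(2,2,2-trichloroethyl carbonate); 9 benzoic acid
Product: 11 (1S,2R,3R,4S)-cyclohex-5-ene-1,2,3,4-tetrayl 1,4-dibenzoate 2,3-bis(2,2,2-trichloroethyl carbonate), via monobenzoate tris-carbonate 10 (not isolated)
Conditions: Pd2(dba)3·CHCl3 (2.5 mol %), N,N'-[(1S,2S)-cyclohexane-1,2-diyl]bis[2-(diphenylphosphino)benzamide] (7.5 mol %), 9 (2.2 equiv) with NaOH (2.2 equiv) as sodium benzoate, (n-C6H13)4NBr, CH2Cl2/H2O, rt
Reagents that add atoms: benzoic acid (second equivalent of 9), O=C(O)c1ccccc1
Why: This is a Tsuji–Trost allylic substitution run as a dynamic kinetic asymmetric transformation: zerovalent palladium ionises an allylic carbonate of either enantiomer of 8 with inversion, and because the three remaining carbonate-bearing carbons make the resulting η3-allyl–PdL2 cation over C4–C5–C6 meso, both enantiomers converge on one intermediate. Benzoate attacks an allyl terminus on the face opposite palladium (second inversion, net retention at carbon) and the chiral pocket of the ligand decides which enantiotopic terminus is taken, giving monobenzoate 10 of one enantiomeric series. In 10 only one allylic carbonate is left; its ionisation and attack by a second benzoate at the same carbon, which is again the terminus the ligand prefers (matched case), forms the second C–O bond and gives C2-symmetric 11. No ring is closed. C1 and C4 are set as S by the ligand-controlled choice of terminus together with the double-inversion retention, and C2 and C3 (both R) ride unchanged on the enantiomeric series so selected. The step needs convergence of both substrate enantiomers, terminus selection and clean retention; the first is secured by four identical, fast-ionising trichloroethyl carbonates, the second by the ligand, the third by a soft carboxylate that attacks carbon and not the metal. Benzoate is a far poorer leaving group than the carbonate, so 11 accumulates, and wrong-series monobenzoate should be diverted by the same ligand preference to a separable vicinal dibenzoate, which should raise the enantiomeric purity of 11. The closest known reaction type is this same dynamic allylic substitution of racemic conduritol B tetracarbonates by carboxylates under zerovalent palladium.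

Step 7
Reactants: 11 (1S,2R,3R,4S)-cyclohex-5-ene-1,2,3,4-tetrayl 1,4-dibenzoate 2,3-bis(2,2,2-trichloroethyl carbonate)
Product: 12 (1S,2S,3S,4S)-2,3-dihydroxycyclohex-5-ene-1,4-diyl dibenzoate
Conditions: Zn dust, AcOH/THF, rt (vented to a scrubber)
Reagents that add atoms: none
Why: Reductive fragmentation of the trichloroethyl carbonates: zinc inserts into a C–Cl bond and the β-chloro organozinc species collapses to 1,1-dichloroethene, CO2 and the alcohol; benzoates and the alkene are inert, and the acidic medium suppresses benzoate migration to the freed hydroxyls.

Step 8
Reactants: 12 (1S,2S,3S,4S)-2,3-dihydroxycyclohex-5-ene-1,4-diyl dibenzoate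
Product: 13 2,3-O-isopropylidene acetal of 12, (3aR,4S,7S,7aR)-2,2-dimethyl-3a,4,7,7a-tetrahydro-1,3-benzodioxole-4,7-diyl dibenzoate (trans-fused dioxolane, benzoates on O-1 and O-4)
Conditions: Me2C(OMe)2, CSA (cat.), acetone, 4 Å sieves, rt
Reagents that add atoms: 2,2-dimethoxypropane, COC(C)(C)OC
Why: Acid-catalysed transacetalisation closes a trans-fused dioxolane on the diequatorial diol in a non-nucleophilic medium that leaves the benzoates alone; the acetal is base-stable, locks O-2/O-3 equatorial and comes off later under mild acid.

Step 9
Reactants: 13 2,3-O-isopropylidene 1,4-dibenzoate
Product: 14 (1S,2R,3R,4S)-1-hydroxy-2,3-O-isopropylidene 4-benzoate (allylic alcohol at C1)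
Conditions: K2CO3 (0.3 equiv), MeOH/THF, 0 °C, stopped at partial conversion; recovered 13 recycled
Reagents that add atoms: none
Why: Base-catalysed methanolysis of one benzoate; the two benzoates of C2-symmetric 13 are homotopic, so either cleavage gives 14 and only over-reaction has to be managed, by stopping early and returning recovered 13.

Step 10
Reactants: 14 allylic alcohol
Product: 15 (2S,3R,4S)-4-benzoyloxy-2,3-O-isopropylidenecyclohex-5-en-1-one
Conditions: MnO2 (activated, excess), CH2Cl2, rt
Reagents that add atoms: none
Why: MnO2 oxidation is selective for allylic alcohols and neutral, which suits an enone with an acidic C2–H; the acetal holds the C3–O bond equatorial, out of alignment with the enolate π system, so β-elimination is stereoelectronically disfavoured.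

Step 11
Reactants: 15 enone
Product: 16 (2R,3R,4S)-4-benzoyloxy-2,3-O-isopropylidene-1-methylenecyclohex-5-ene
Conditions: Zn/CH2Br2/TiCl4 reagent (pre-formed, THF, 0 °C), then 15 in CH2Cl2, 0 °C to rt
Reagents that add atoms: dibromomethane, BrCBr
Why: Takai–Lombardo methylenation: the reagent pre-formed from Zn, CH2Br2 and TiCl4 is non-basic and reacts with ketones far faster than with esters, so the enolisable enone should give the exocyclic diene without epimerising C2 or attacking the benzoate.

Step 12
Reactants: 16 exocyclic diene
Product: 17 (1R,2S,3R,4S)-4-benzoyloxy-1-hydroxy-1-(hydroxymethyl)-2,3-O-isopropylidenecyclohex-5-ene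
Conditions: K2OsO2(OH)4 (2 mol %), NMO (1.2 equiv), acetone/H2O, 0 °C
Reagents that add atoms: N-methylmorpholine N-oxide, C[N+]1([O-])CCOCC1; water, O
Why: Catalytic OsO4 syn-dihydroxylation with NMO as reoxidant: the terminal 1,1-disubstituted alkene is more accessible and more electron-rich than the ring alkene next to the benzoate-bearing C4, and OsO4 adds anti to the allylic C2–O bond, from the equatorial direction of the acetal-locked half-chair, which sets O-1 trans to O-2 (1R) and leaves C7 cis to O-2.

Step 13
Reactants: 17 diol; 9 benzoic acid
Product: 18 (1R,2S,3R,4S)-4-benzoyloxy-1-(benzoyloxymethyl)-1-hydroxy-2,3-O-isopropylidenecyclohex-5-ene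
Conditions: 9 (1.1 equiv), EDC·HCl, DMAP (cat.), CH2Cl2, 0 °C to rt
Reagents that add atoms: none
Why: Steglich esterification; the primary C7 hydroxyl is acylated far faster than the hindered tertiary C1 hydroxyl and no other hydroxyl is free.

Step 14
Reactants: 18 acetonide dibenzoate
Product: 19 kweichowenol B, [(1R,2S,3S,4S)-4-benzoyloxy-1,2,3-trihydroxycyclohex-5-en-1-yl]methyl benzoate
Conditions: AcOH/H2O (4:1), 40 °C
Reagents that add atoms: none
Why: Acid-catalysed hydrolysis of the strained trans-fused acetonide needs only mild aqueous acid, under which the benzoates should neither hydrolyse nor migrate and the electron-poor allylic C–O bonds should not ionise; no stereocentre is touched.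

## Compound list

1 | 1,4-benzoquinone | O=C1C=CC(=O)C=C1 | starting material
2 | racemic trans-5,6-dibromocyclohex-2-ene-1,4-dione (one enantiomer drawn) | O=C1C=CC(=O)[C@@H](Br)[C@@H]1Br | intermediate
3 | racemic all-trans 5,6-dibromocyclohex-2-ene-1,4-diol (one enantiomer drawn) | O[C@H]1C=C[C@H](O)[C@@H](Br)[C@@H]1Br | intermediate
4 | racemic all-trans 5,6-dibromocyclohex-2-ene-1,4-diyl diacetate (one enantiomer drawn) | CC(=O)O[C@H]1C=C[C@H](OC(C)=O)[C@@H](Br)[C@@H]1Br | intermediate (not isolated)
5 | racemic conduritol B tetraacetate (one enantiomer drawn) | CC(=O)O[C@H]1C=C[C@H](OC(C)=O)[C@@H](OC(C)=O)[C@@H]1OC(C)=O | intermediate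
6 | racemic conduritol B (one enantiomer drawn) | O[C@H]1C=C[C@H](O)[C@@H](O)[C@@H]1O | intermediate
7 | 2,2,2-trichloroethyl chloroformate | ClC(=O)OCC(Cl)(Cl)Cl | starting material
8 | racemic conduritol B tetrakis(2,2,2-trichloroethyl carbonate) (one enantiomer drawn) | ClC(Cl)(Cl)COC(=O)O[C@H]1C=C[C@H](OC(=O)OCC(Cl)(Cl)Cl)[C@@H](OC(=O)OCC(Cl)(Cl)Cl)[C@@H]1OC(=O)OCC(Cl)(Cl)Cl | intermediate
9 | benzoic acid | O=C(O)c1ccccc1 | starting material
10 | (1S,2R,3R,4S)-cyclohex-5-ene-1,2,3,4-tetrayl 1-benzoate 2,3,4-tris(2,2,2-trichloroethyl carbonate) | O=C(O[C@H]1C=C[C@H](OC(=O)OCC(Cl)(Cl)Cl)[C@@H](OC(=O)OCC(Cl)(Cl)Cl)[C@@H]1OC(=O)OCC(Cl)(Cl)Cl)c1ccccc1 | intermediate (not isolated)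
11 | (1S,2R,3R,4S)-cyclohex-5-ene-1,2,3,4-tetrayl 1,4-dibenzoate 2,3-bis(2,2,2-trichloroethyl carbonate) | O=C(O[C@H]1C=C[C@H](OC(=O)c2ccccc2)[C@@H](OC(=O)OCC(Cl)(Cl)Cl)[C@@H]1OC(=O)OCC(Cl)(Cl)Cl)c1ccccc1 | intermediate
12 | (1S,2S,3S,4S)-2,3-dihydroxycyclohex-5-ene-1,4-diyl dibenzoate | O=C(O[C@H]1C=C[C@H](OC(=O)c2ccccc2)[C@@H](O)[C@@H]1O)c1ccccc1 | intermediate
13 | (3aR,4S,7S,7aR)-2,2-dimethyl-3a,4,7,7a-tetrahydro-1,3-benzodioxole-4,7-diyl dibenzoate | O=C(O[C@H]1C=C[C@H](OC(=O)c2ccccc2)[C@H]3OC(C)(C)O[C@H]13)c1ccccc1 | intermediate
14 | mono-benzoate of the 2,3-O-isopropylidene tetrol, (1S,2R,3R,4S), O-1 free and O-4 benzoylated | O[C@H]1C=C[C@H](OC(=O)c2ccccc2)[C@H]3OC(C)(C)O[C@H]13 | intermediate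
15 | (2S,3R,4S)-4-benzoyloxy-2,3-O-isopropylidenecyclohex-5-en-1-one | O=C1C=C[C@H](OC(=O)c2ccccc2)[C@H]3OC(C)(C)O[C@H]13 | intermediate
16 | (2R,3R,4S)-4-benzoyloxy-2,3-O-isopropylidene-1-methylenecyclohex-5-ene | C=C1C=C[C@H](OC(=O)c2ccccc2)[C@H]3OC(C)(C)O[C@H]13 | intermediate
17 | (1R,2S,3R,4S)-4-benzoyloxy-1-hydroxy-1-(hydroxymethyl)-2,3-O-isopropylidenecyclohex-5-ene | OC[C@]1(O)C=C[C@H](OC(=O)c2ccccc2)[C@H]3OC(C)(C)O[C@H]13 | intermediate
18 | (1R,2S,3R,4S)-4-benzoyloxy-1-(benzoyloxymethyl)-1-hydroxy-2,3-O-isopropylidenecyclohex-5-ene | O=C(OC[C@]1(O)C=C[C@H](OC(=O)c2ccccc2)[C@H]3OC(C)(C)O[C@H]13)c1ccccc1 | intermediate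
19 | kweichowenol B, [(1R,2S,3S,4S)-4-benzoyloxy-1,2,3-trihydroxycyclohex-5-en-1-yl]methyl benzoate | O=C(OC[C@]1(O)C=C[C@H](OC(=O)c2ccccc2)[C@@H](O)[C@@H]1O)c1ccccc1 | target

## Step count and least certain steps

Total: 14 steps. Longest linear sequence: 14 steps from 1 (7 and 9 enter as purchased building blocks).

Step 6 (key step). The dynamic process may stall into a kinetic resolution if the mismatched enantiomer of 8 ionises too slowly. The carbonates may also hydrolyse in the two-phase medium, and the second substitution may go to the wrong allyl terminus. The fallback sets out from 5 and returns at 12. Racemic 5 is treated with the same Pd2(dba)3·CHCl3/ligand system and sodium benzoate. Acetate is a much poorer leaving group, so only the matched enantiomer should ionise (kinetic resolution in place of dynamic convergence). Two retentive substitutions carry it to (1S,2R,3R,4S)-cyclohex-5-ene-1,2,3,4-tetrayl 2,3-diacetate 1,4-dibenzoate F1, and the slow enantiomer of 5 is separated. HCl in MeOH (from AcCl) then cleaves the two acetates and spares the benzoates, giving 12. Half of the material is given up, but the labile carbonates and steps 4, 5 and 7 are avoided.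

Step 9. Cleavage of the two homotopic benzoates is statistical, so over-cleavage and incomplete conversion limit the throughput. The fallback sets out from 13 and returns at 15. Both benzoates are removed (K2CO3, MeOH, to completion) to give the C2-symmetric (1S,2R,3R,4S)-2,3-O-isopropylidenecyclohex-5-ene-1,4-diol F2. MnO2 oxidises one allylic hydroxyl; the second, now γ to an enone, should react far more slowly, so (2S,3R,4S)-4-hydroxy-2,3-O-isopropylidenecyclohex-5-en-1-one F3 should form non-statistically. Esterification of F3 with 9 (EDC·HCl, DMAP) gives 15. This costs one step and replaces the benzoate set in the key step by a new one.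

Step 11. Residual Lewis acidity of the Zn/CH2Br2/TiCl4 reagent may open the strained acetal or ionise the allylic benzoate of the diene, and enolisation or ester methylenation may compete. The fallback sets out from 15 and returns at 16 by a two-stage Peterson olefination. Me3SiCH2MgCl with CeCl3 (THF, −78 °C) should add 1,2 to the ketone without enolising it, giving (2S,3R,4S)-4-benzoyloxy-1-hydroxy-2,3-O-isopropylidene-1-(trimethylsilylmethyl)cyclohex-5-ene F4 (C1 epimers, inconsequential). KN(SiMe3)2 in THF at 0 °C then triggers syn elimination of silanolate to give 16.

Step 12. The osmylation may show poor facial selectivity at the exocyclic alkene (equatorial against axial approach) or poor site selectivity against the ring alkene. The fallback sets out from 15 and returns at 18, bypassing 16 and 17. Dimethylsulfonium methylide (Me3SI, KN(SiMe3)2, THF, −20 °C; Corey–Chaykovsky epoxidation) adds irreversibly and should approach the C1 carbonyl axially. That places C7 axial (cis to O-2) and the oxirane oxygen equatorial (trans to O-2), giving (1R,2S,3R,4S)-4-benzoyloxy-1,7-epoxy-2,3-O-isopropylidene-1-methylcyclohex-5-ene F5, the spiro-oxirane at C1. Opening of F5 at the primary C7 by benzoate (9, catalytic Cs2CO3, DMF, 60 °C) gives 18 directly. The C1 configuration then comes from C–C bond formation on one face instead of C–O bond formation on the other; the price is a basic reagent on a base-sensitive enone.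

Step 14. Acyl migration to the newly freed hydroxyls, or slow hydrolysis that tempts forcing conditions and then ionisation at the allylic positions, may erode the last step. The fallback sets out from 17 and returns at 19 by reversing the order of the last two operations. The acetonide of 17 is hydrolysed first (aqueous AcOH) to (1R,2S,3S,4S)-4-benzoyloxy-1-(hydroxymethyl)cyclohex-5-ene-1,2,3-triol F6. The primary C7 hydroxyl is then acylated selectively with vinyl benzoate and immobilised Candida antarctica lipase B under neutral conditions to give 19, so the final product never meets acid.

## Further compounds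

F1 | step 6 | (1S,2R,3R,4S)-cyclohex-5-ene-1,2,3,4-tetrayl 2,3-diacetate 1,4-dibenzoate | O=C(O[C@H]1C=C[C@H](OC(=O)c2ccccc2)[C@@H](OC(C)=O)[C@@H]1OC(C)=O)c1ccccc1
F2 | step 9 | (1S,2R,3R,4S)-2,3-O-isopropylidenecyclohex-5-ene-1,4-diol | O[C@H]1C=C[C@H](O)[C@H]2OC(C)(C)O[C@H]12
F3 | step 9 | (2S,3R,4S)-4-hydroxy-2,3-O-isopropylidenecyclohex-5-en-1-one | O=C1C=C[C@H](O)[C@H]2OC(C)(C)O[C@H]12
F4 | step 11 | (2S,3R,4S)-4-benzoyloxy-1-hydroxy-2,3-O-isopropylidene-1-(trimethylsilylmethyl)cyclohex-5-ene (C1 epimers) | C[Si](C)(C)CC1(O)C=C[C@H](OC(=O)c2ccccc2)[C@H]3OC(C)(C)O[C@H]13
F5 | step 12 | (1R,2S,3R,4S)-4-benzoyloxy-1,7-epoxy-2,3-O-isopropylidene-1-methylcyclohex-5-ene (spiro-oxirane at C1, oxirane O trans to O-2, C7 cis to O-2) | C5O[C@]51C=C[C@H](OC(=O)c2ccccc2)[C@H]3OC(C)(C)O[C@H]13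
F6 | step 14 | (1R,2S,3S,4S)-4-benzoyloxy-1-(hydroxymethyl)cyclohex-5-ene-1,2,3-triol | OC[C@]1(O)C=C[C@H](OC(=O)c2ccccc2)[C@@H](O)[C@@H]1O
A1 | alternative 1 | cyclohexa-1,3-diene | C1=CC=CCC1
A2 | alternative 1 | (1R,6S)-7-oxabicyclo[4.1.0]hept-2-ene | C1C=C[C@H]2O[C@H]2C1
A3 | alternative 2 | 3-hydroxy-2-pyrone | O=C1OC=CC=C1O
A4 | alternative 2 | (E)-hex-3-ene-2,5-dione | CC(=O)/C=C/C(C)=O
A5 | alternative 2 | trans-7,8-diacetyl-4-hydroxy-2-oxabicyclo[2.2.2]oct-5-en-3-one (acetyl next to the carbinol bridgehead syn to the lactone bridge) | O=C2[C@]1(O)C=C[C@H](O2)[C@@H](C(C)=O)[C@@H]1C(C)=O
A6 | alternative 3 | benzoic acid | O=C(O)c1ccccc1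
A7 | alternative 3 | (1S,2R)-1,2-dihydroxycyclohexa-3,5-diene-1-carboxylic acid | OC(=O)[C@]1(O)C=CC=C[C@H]1O
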